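## Retrosynthetic overview
1. Target 15 ⇒ all-trans 3,4-diarylcyclobutanecarbaldehyde 12. An oxidative 4→6 ring expansion breaks the doubly benzylic ring bond and re-bonds that benzylic carbon to the neighbouring arene (C1–C8a); the C3=C4 enal forms in the same step.
2. 12 ⇒ head-to-head crossed [2+2] of enal 6 (as a chiral eniminium ion) with cinnamyl acetate 8. This makes the C2–C3 bond of the target and sets C2.
3. 6 and 8 ⇒ two Heck reactions of a single aryl iodide 4, with acrolein and with allyl acetate.
4. 4 ⇒ catechol by O-methylation, para-iodination and O-acetylation.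
5. Ring order: arenes (bought), then the cyclobutane, then the dihydronaphthalene ring last.

Assumption: the (S)-amine in step 6 shields the face predicted by the usual E-iminium/s-trans model. If the sense of induction proves opposite, the (R)-amine is used.

## Route

Step 1
Reactants: 1 catechol
Product: 2 guaiacol (2-methoxyphenol)
Conditions: MeI (1.0 equiv), K2CO3 (1.0 equiv), acetone, reflux
Reagents that add atoms: iodomethane, CI
Why: Williamson ether synthesis with one equivalent of MeI on the monoanion; neutral veratrole is removed by base extraction and the more polar residual catechol by chromatography or distillation.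

Step 2
Reactants: 2 guaiacol
Product: 3 4-iodo-2-methoxyphenol
Conditions: NIS (1.0 equiv), TsOH (10 mol %), MeCN, 0 °C to rt
Reagents that add atoms: N-iodosuccinimide, O=C1CCC(=O)N1I
Why: Electrophilic aromatic iodination in which the free OH is the strongest director and sends iodine to its unhindered para position.

Step 3
Reactants: 3 4-iodo-2-methoxyphenol
Product: 4 4-iodo-2-methoxyphenyl acetate
Conditions: Ac2O, pyridine, CH2Cl2, rt
Reagents that add atoms: acetic anhydride, CC(=O)OC(C)=O
Why: O-acetylation, which raises the oxidation potential of the arene so that it survives Ag(I) in step 5 and does not transfer an electron to the excited iminium ion in step 6.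

Step 4
Reactants: 4 4-iodo-2-methoxyphenyl acetate; 5 acrolein
Product: 6 (E)-4-acetoxy-3-methoxycinnamaldehyde
Conditions: Pd(OAc)2 (3 mol %), n-Bu4NCl, NaHCO3, DMF, 50 °C
Reagents that add atoms: none
Why: Mizoroki–Heck reaction under Jeffery conditions, mild enough for acrolein and the aryl acetate, with syn insertion and syn β-H elimination giving the E-enal.

Step 5
Reactants: 4 4-iodo-2-methoxyphenyl acetate; 7 allyl acetate
Product: 8 (E)-3-(4-acetoxy-3-methoxyphenyl)allyl acetate
Conditions: Pd(OAc)2 (5 mol %), Ag2CO3 (0.6 equiv), PhMe, 110 °C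
Reagents that add atoms: none
Why: Silver-promoted (cationic Pd) Mizoroki–Heck reaction of an allylic ester, in which carbonyl coordination to Pd favours β-H over β-OAc elimination and gives the E-cinnamyl acetate.

Step 6
Reactants: 6 (E)-4-acetoxy-3-methoxycinnamaldehyde; 8 (E)-3-(4-acetoxy-3-methoxyphenyl)allyl acetate
Product: 11 (1R,2R,3S,4S)-2-(acetoxymethyl)-3,4-bis(4-acetoxy-3-methoxyphenyl)cyclobutane-1-carbaldehyde, via eniminium tetrafluoroborate 9 (not isolated), via cyclobutyl iminium tetrafluoroborate 10 (not isolated)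
Conditions: (S)-2-[methoxy(diphenyl)methyl]pyrrolidine·HBF4 (1.0 equiv), 4 Å MS, MeCN, rt; then 8 (3 equiv, excess recovered), [Ru(bpy)3](PF6)2 (2.5 mol %), 458 nm LED, rt; then aq NaHCO3/THF
Reagents that add atoms: water, O
Why: Triplet-sensitised crossed [2+2] photocycloaddition of a chiral eniminium ion, stepwise via a 1,4-diradical: the Ru sensitiser can excite only 9, whose α-carbon bonds to the CH2OAc-bearing alkene carbon to give a bis-benzylic diradical that closes head-to-head to the all-trans ring, while the CPh2OMe group shields one face of the E,s-trans eniminium and so sets C1 (R) and, through the trans closure, C2 (R), C3 (S) and C4 (S); minor diastereomers are removed by chromatography.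

Step 7
Reactants: 11 (1R,2R,3S,4S)-2-(acetoxymethyl)-3,4-bis(4-acetoxy-3-methoxyphenyl)cyclobutane-1-carbaldehyde
Product: 12 (1R,2R,3S,4S)-2-(acetoxymethyl)-3,4-bis(4-hydroxy-3-methoxyphenyl)cyclobutane-1-carbaldehyde
Conditions: NH4OAc (10 equiv), MeOH–H2O 4:1, rt
Reagents that add atoms: none
Why: Chemoselective transesterification in which aryl acetates (phenoxide leaving group) cleave far faster than the primary alkyl acetate, and the neutral buffer avoids base-induced push–pull opening of the donor–acceptor cyclobutane; C2 is not touched.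

Step 8
Reactants: 12 (1R,2R,3S,4S)-2-(acetoxymethyl)-3,4-bis(4-hydroxy-3-methoxyphenyl)cyclobutane-1-carbaldehyde
Product: 15 [(1S,2R)-3-formyl-7-hydroxy-1-(4-hydroxy-3-methoxyphenyl)-6-methoxy-1,2-dihydronaphthalen-2-yl]methyl acetate, via bis(quinone methide) 13 (not isolated), via enal quinone methide 14 (not isolated)
Conditions: PhI(OAc)2 (1.0 equiv, added over 1 h), HFIP–CH2Cl2 1:4, −30 to 0 °C
Reagents that add atoms: none
Why: Proposed new method: oxidative 4→6 ring expansion of a 1,2-bis(4-hydroxyaryl)cyclobutane, in which two-electron oxidation of either phenol gives a phenoxenium ion whose para carbon sits next to the strained ring, so the doubly benzylic C3–C4 bond breaks heterolytically (Grob-type, ring strain released, the departing carbon being a 4-hydroxybenzyl cation) to give 13, the quinone methide next to the acidic formyl C–H tautomerises to the (E)-enal phenol 14, and in HFIP the arene carbon para to OMe closes onto the remaining quinone methide anti to CH2OAc (Friedel–Crafts 1,6-addition), so that C2 (R) is carried over unchanged and C1 (S) is set trans by substrate control; the closest known reaction types are iodine(III) or Ag2O oxidation of 4-alkylguaiacols to p-quinone methides, the electron-transfer-induced conversion of 1,2-dianisylcyclobutanes into 1-aryl-1,2-dihydronaphthalenes, and the biomimetic cyclisation of 8–8′ bis(quinone methides) to aryldihydronaphthalene lignans.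

## Compound list
1 | catechol | Oc1ccccc1O | starting material
2 | guaiacol (2-methoxyphenol) | COc1ccccc1O | intermediate
3 | 4-iodo-2-methoxyphenol | COc1cc(I)ccc1O | intermediate
4 | 4-iodo-2-methoxyphenyl acetate | COc1cc(I)ccc1OC(C)=O | intermediate
5 | acrolein | C=CC=O | starting material
6 | (E)-4-acetoxy-3-methoxycinnamaldehyde | COc1cc(/C=C/C=O)ccc1OC(C)=O | intermediate
7 | allyl acetate | C=CCOC(C)=O | starting material
8 | (E)-3-(4-acetoxy-3-methoxyphenyl)allyl acetate | COc1cc(/C=C/COC(C)=O)ccc1OC(C)=O | intermediate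
9 | (S,E,E)-eniminium tetrafluoroborate from 6 and (S)-2-[methoxy(diphenyl)methyl]pyrrolidine | COC(c1ccccc1)(c1ccccc1)[C@@H]1CCC/[N+]1=C\C=C\c1ccc(OC(C)=O)c(OC)c1.F[B-](F)(F)F | intermediate (not isolated)
10 | iminium tetrafluoroborate of 11 with the same (S)-amine | COC(c1ccccc1)(c1ccccc1)[C@@H]1CCC/[N+]1=C\[C@H]1[C@H](COC(C)=O)[C@@H](c2ccc(OC(C)=O)c(OC)c2)[C@@H]1c1ccc(OC(C)=O)c(OC)c1.F[B-](F)(F)F | intermediate (not isolated)
11 | (1R,2R,3S,4S)-2-(acetoxymethyl)-3,4-bis(4-acetoxy-3-methoxyphenyl)cyclobutane-1-carbaldehyde (all-trans) | O=C[C@H]1[C@H](COC(C)=O)[C@@H](c2ccc(OC(C)=O)c(OC)c2)[C@@H]1c1ccc(OC(C)=O)c(OC)c1 | intermediate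
12 | (1R,2R,3S,4S)-2-(acetoxymethyl)-3,4-bis(4-hydroxy-3-methoxyphenyl)cyclobutane-1-carbaldehyde (all-trans) | O=C[C@H]1[C@H](COC(C)=O)[C@@H](c2ccc(O)c(OC)c2)[C@@H]1c1ccc(O)c(OC)c1 | intermediate
13 | (2R,3R)-3-formyl-4-(3-methoxy-4-oxocyclohexa-2,5-dien-1-ylidene)-2-[(3-methoxy-4-oxocyclohexa-2,5-dien-1-ylidene)methyl]butyl acetate | COC1=CC(=C[C@@H](C=O)[C@H](COC(C)=O)C=C2C=CC(=O)C(OC)=C2)C=CC1=O | intermediate (not isolated)
14 | (2R,3E)-3-formyl-4-(4-hydroxy-3-methoxyphenyl)-2-[(3-methoxy-4-oxocyclohexa-2,5-dien-1-ylidene)methyl]but-3-en-1-yl acetate | COc1cc(/C=C(/C=O)[C@H](COC(C)=O)C=C2C=CC(=O)C(OC)=C2)ccc1O | intermediate (not isolated)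
15 | [(1S,2R)-3-formyl-7-hydroxy-1-(4-hydroxy-3-methoxyphenyl)-6-methoxy-1,2-dihydronaphthalen-2-yl]methyl acetate (1,2-trans) | COc1cc([C@H]2c3cc(O)c(OC)cc3C=C(C=O)[C@@H]2COC(C)=O)ccc1O | target

## Step count and risks
Total steps: 8. Longest linear sequence: 7 (steps 1, 2, 3, 4, 6, 7, 8).

**Risk 1 (step 8, the proposed new step).**
- What can go wrong: oxidative cycloreversion to the two styrenes, C–H instead of C–C loss at the benzylic carbon, over-oxidation of 15 to the arylnaphthalene, or loss of the C2–H of 14 to give an achiral diene.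
- Fallback: it sets out from 12 and comes back at 15, using known electron-transfer chemistry on aryl ethers instead of phenol oxidation.
- 12 is silylated (TBSCl, imidazole, DMF) to (1R,2R,3S,4S)-2-(acetoxymethyl)-3,4-bis[4-(tert-butyldimethylsilyloxy)-3-methoxyphenyl]cyclobutane-1-carbaldehyde F1.
- F1 is irradiated (>400 nm) with chloranil (1.1 equiv) in MeCN. This photoinduced electron transfer is known to turn 1,2-bis(4-alkoxyphenyl)cyclobutanes into 1-aryl-1,2-dihydronaphthalenes through the cyclobutane radical cation.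
- The product is [(1S,2R)-7-(tert-butyldimethylsilyloxy)-1-[4-(tert-butyldimethylsilyloxy)-3-methoxyphenyl]-3-formyl-6-methoxy-1,2-dihydronaphthalen-2-yl]methyl acetate F2, and Et3N·3HF in THF then frees 15.

**Risk 2 (step 6).**
- What can go wrong: the internal alkene 8 may react sluggishly, and the diastereomer ratio or ee may be moderate.
- Fallback: it sets out from 6 and 8 and comes back at 11, separating ring construction from enantiocontrol.
- The same sensitised cycloaddition is run with achiral pyrrolidine·HBF4 (30 mol %, catalyst) to give racemic all-trans 2-(acetoxymethyl)-3,4-bis(4-acetoxy-3-methoxyphenyl)cyclobutane-1-carbaldehyde F3.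
- Condensation with (1R,2R)-N,N′-dimethyl-1,2-diphenylethane-1,2-diamine (Et2O, 4 Å MS) gives two chromatographically separable aminals.
- These are (4R,5R)-2-[(1R,2R,3S,4S)-cyclobutyl]-1,3-dimethyl-4,5-diphenylimidazolidine F4, which is kept, and its (1S,2S,3R,4R)-cyclobutyl diastereomer F5, which is discarded.
- Mild hydrolysis of F4 (aq AcOH, or SiO2/H2O) returns enantiopure 11.

**Risk 3 (step 5).**
- What can go wrong: β-acetoxy elimination to the allylarene, or E/Z and regioisomer mixtures.
- Fallback: it sets out from 6 and comes back at 8 by a redox route instead of a C–C coupling.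
- Luche reduction (NaBH4, CeCl3·7H2O, MeOH, 0 °C) gives (E)-4-(3-hydroxyprop-1-en-1-yl)-2-methoxyphenyl acetate F6.
- Acetylation with Ac2O/pyridine then gives 8 and also repairs any phenolic acetate lost during the reduction.

## Further compounds
F1 | step 8 | (1R,2R,3S,4S)-2-(acetoxymethyl)-3,4-bis[4-(tert-butyldimethylsilyloxy)-3-methoxyphenyl]cyclobutane-1-carbaldehyde | O=C[C@H]1[C@H](COC(C)=O)[C@@H](c2ccc(O[Si](C)(C)C(C)(C)C)c(OC)c2)[C@@H]1c1ccc(O[Si](C)(C)C(C)(C)C)c(OC)c1
F2 | step 8 | [(1S,2R)-7-(tert-butyldimethylsilyloxy)-1-[4-(tert-butyldimethylsilyloxy)-3-methoxyphenyl]-3-formyl-6-methoxy-1,2-dihydronaphthalen-2-yl]methyl acetate | COc1cc([C@H]2c3cc(O[Si](C)(C)C(C)(C)C)c(OC)cc3C=C(C=O)[C@@H]2COC(C)=O)ccc1O[Si](C)(C)C(C)(C)C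
F3 | step 6 | racemic all-trans 2-(acetoxymethyl)-3,4-bis(4-acetoxy-3-methoxyphenyl)cyclobutane-1-carbaldehyde (1:1 mixture of 11 and its enantiomer; the SMILES shows the enantiomer) | O=C[C@@H]1[C@@H](COC(C)=O)[C@H](c2ccc(OC(C)=O)c(OC)c2)[C@H]1c1ccc(OC(C)=O)c(OC)c1
F4 | step 6 | (4R,5R)-2-[(1R,2R,3S,4S)-2-(acetoxymethyl)-3,4-bis(4-acetoxy-3-methoxyphenyl)cyclobutyl]-1,3-dimethyl-4,5-diphenylimidazolidine | CN1[C@H](c2ccccc2)[C@@H](c2ccccc2)N(C)C1[C@H]3[C@H](COC(C)=O)[C@@H](c4ccc(OC(C)=O)c(OC)c4)[C@@H]3c5ccc(OC(C)=O)c(OC)c5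
F5 | step 6 | (4R,5R)-2-[(1S,2S,3R,4R)-2-(acetoxymethyl)-3,4-bis(4-acetoxy-3-methoxyphenyl)cyclobutyl]-1,3-dimethyl-4,5-diphenylimidazolidine | CN1[C@H](c2ccccc2)[C@@H](c2ccccc2)N(C)C1[C@@H]3[C@@H](COC(C)=O)[C@H](c4ccc(OC(C)=O)c(OC)c4)[C@H]3c5ccc(OC(C)=O)c(OC)c5
F6 | step 5 | (E)-4-(3-hydroxyprop-1-en-1-yl)-2-methoxyphenyl acetate | COc1cc(/C=C/CO)ccc1OC(C)=O
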